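## Retrosynthetic overview

1. Target 27 comes from (2S)-flavanone 26 by removal of three MOM ethers; C2 is fixed by a catalyst-controlled kinetic resolution (asymmetric transfer hydrogenation) of the C2-epimeric flavanone 25.
2. Ring C is the only ring made (rings A and B are bought as arenes) and is closed last, by oxa-Michael addition in chalcone 24. The key C–C bond is made just before, in the intermolecular Claisen–Schmidt aldol condensation of methyl ketone 20 (ring A with side chain) and aldehyde 22 (ring B).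
3. Ketone 20 comes from ortho-acylation of phenol 17, whose only free ring positions are the two equivalent ones next to OH; this forces the side chain to sit between the two MOM-protected oxygens (later C6).
4. Phenol 17 comes from an sp3–sp2 Negishi coupling of aryl iodide 14 (phloroglucinol, metalation between two OMOM groups) with the zinc reagent made from (R)-lavandulyl iodide 9.
5. Iodide 9 comes from (R)-lavandulol 8, made by Evans deconjugative α-prenylation of N-senecioyl oxazolidinone 4, which sets the side-chain stereocentre.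

Assumption: the target is read as (2S) at C2 of the chromanone and (S) at the side-chain stereocentre, which is the spatial arrangement of (R)-lavandulol.

Abbreviations in step names: Lav = (2S)-5-methyl-2-(prop-1-en-2-yl)hex-4-en-1-yl, i.e. CH2–CH(isopropenyl)–CH2–CH=CMe2; MOM = methoxymethyl; TIPS = tri(propan-2-yl)silyl. Full names are in the compound list.

## Route

Step 1
Reactants: 1 (4R)-4-benzyl-1,3-oxazolidin-2-one; 2 3-methylbut-2-enoyl chloride
Product: 4 (4R)-4-benzyl-3-(3-methylbut-2-enoyl)-1,3-oxazolidin-2-one, via lithium oxazolidinide 3 (not isolated)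
Conditions: n-BuLi (1.05 equiv), THF, −78 °C; then 2, −78 → 0 °C
Reagents that add atoms: none
Why: N-acylation of the lithiated Evans auxiliary by the acid chloride (acyl substitution), which leaves the auxiliary stereocentre untouched.

Step 2
Reactants: 4 (4R)-4-benzyl-3-(3-methylbut-2-enoyl)-1,3-oxazolidin-2-one; 5 1-bromo-3-methylbut-2-ene
Product: 7 (4R)-4-benzyl-3-[(2R)-5-methyl-2-(prop-1-en-2-yl)hex-4-enoyl]-1,3-oxazolidin-2-one, via sodium dienolate 6 (not isolated)
Conditions: NaN(SiMe3)2 (1.1 equiv), THF, −78 °C, 45 min; then 5 (3 equiv), −78 → −40 °C; NH4Cl quench cold; chromatography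
Reagents that add atoms: none
Why: Evans deconjugative α-alkylation, in which γ-deprotonation gives the chelated (Z)-dienolate that is prenylated at the α-carbon on the face away from the benzyl group, setting the (2R) stereocentre (minor diastereomer removed on silica) and shifting the alkene into the isopropenyl position.

Step 3
Reactants: 7 (4R)-4-benzyl-3-[(2R)-5-methyl-2-(prop-1-en-2-yl)hex-4-enoyl]-1,3-oxazolidin-2-one
Product: 8 (2R)-5-methyl-2-(prop-1-en-2-yl)hex-4-en-1-ol
Conditions: LiBH4 (2 equiv), H2O (1.1 equiv), Et2O, 0 °C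
Reagents that add atoms: none
Why: Reductive cleavage of the imide by the non-basic hydride LiBH4 gives (R)-lavandulol without epimerising the allylic α-stereocentre and returns the auxiliary.

Step 4
Reactants: 8 (2R)-5-methyl-2-(prop-1-en-2-yl)hex-4-en-1-ol
Product: 9 (3R)-3-(iodomethyl)-2,6-dimethylhepta-1,5-diene
Conditions: PPh3, imidazole, I2, CH2Cl2, 0 °C → rt, dark
Reagents that add atoms: iodine, II
Why: Appel iodination takes place at the primary carbinol carbon, so the adjacent stereocentre is a spectator.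

Step 5
Reactants: 10 benzene-1,3,5-triol
Product: 11 3,5-bis(methoxymethoxy)phenol
Conditions: MOMCl (2.0 equiv), i-Pr2NEt (2.2 equiv), DMF, 0 °C → rt; chromatography
Reagents that add atoms: chloromethyl methyl ether (MOMCl), COCCl
Why: O-alkylation of the phenol gives the bis-ether as the main component of a statistical mixture (expect about 40%), separable on silica from the mono- and tris-ethers.

Step 6
Reactants: 11 3,5-bis(methoxymethoxy)phenol
Product: 12 [3,5-bis(methoxymethoxy)phenoxy]tri(propan-2-yl)silane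
Conditions: TIPSCl (1.2 equiv), imidazole (2 equiv), DMF, rt
Reagents that add atoms: chlorotri(propan-2-yl)silane (TIPSCl), CC(C)[Si](Cl)(C(C)C)C(C)C
Why: Silylation marks the oxygen that will become the ring oxygen with a bulky, non-coordinating group that keeps the next metalation away from its ortho positions.

Step 7
Reactants: 12 [3,5-bis(methoxymethoxy)phenoxy]tri(propan-2-yl)silane
Product: 14 [4-iodo-3,5-bis(methoxymethoxy)phenoxy]tri(propan-2-yl)silane, via aryllithium 13 (not isolated)
Conditions: n-BuLi (1.2 equiv), THF, 0 °C, 1 h; then I2 (1.3 equiv), THF, −78 °C → rt; Na2S2O3 work-up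
Reagents that add atoms: iodine, II
Why: Directed ortho-metalation occurs at the one position flanked by two OMOM directing groups, and iodinolysis of the aryllithium then gives a single regioisomer.

Step 8
Reactants: 9 (3R)-3-(iodomethyl)-2,6-dimethylhepta-1,5-diene; 14 [4-iodo-3,5-bis(methoxymethoxy)phenoxy]tri(propan-2-yl)silane
Product: 16 [3,5-bis(methoxymethoxy)-4-Lav-phenoxy]tri(propan-2-yl)silane, via lavandulylzinc iodide 15 (not isolated)
Conditions: 9, Zn dust (activated with BrCH2CH2Br and Me3SiCl), LiCl, THF, 25–40 °C; then 14, 15 (1.3 equiv), Pd(OAc)2 (3 mol %), SPhos (6 mol %), THF, 25 → 50 °C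
Reagents that add atoms: none
Why: Negishi sp3–sp2 cross-coupling, in which zinc insertion into the primary iodide and fast reductive elimination from the SPhos-ligated palladium (outrunning β-hydride elimination) join side chain and ring while the β-stereocentre takes no part in bond making.

Step 9
Reactants: 16 [3,5-bis(methoxymethoxy)-4-Lav-phenoxy]tri(propan-2-yl)silane
Product: 17 3,5-bis(methoxymethoxy)-4-Lav-phenol
Conditions: Bu4NF (1.1 equiv), THF, 0 °C, 30 min
Reagents that add atoms: none
Why: Fluoride-induced Si–O cleavage frees the phenol while MOM ethers and alkenes are inert.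

Step 10
Reactants: 17 3,5-bis(methoxymethoxy)-4-Lav-phenol
Product: 18 6-hydroxy-2,4-bis(methoxymethoxy)-3-Lav-benzaldehyde
Conditions: MgCl2 (2 equiv), Et3N (4 equiv), (CH2O)n (6 equiv), MeCN, 80 °C, 4 h; aqueous citric acid work-up
Reagents that add atoms: paraformaldehyde (as formaldehyde), C=O
Why: Magnesium-phenoxide-directed ortho-formylation (Casnati–Skattebøl) can only hit the two equivalent positions next to OH, so the carbonyl carbon ends up between the free OH and an OMOM group.

Step 11
Reactants: 18 6-hydroxy-2,4-bis(methoxymethoxy)-3-Lav-benzaldehyde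
Product: 19 2-(1-hydroxyethyl)-3,5-bis(methoxymethoxy)-4-Lav-phenol (both carbinol epimers)
Conditions: MeMgBr (3.5 equiv), THF, −20 → 0 °C; aqueous NH4Cl; used crude
Reagents that add atoms: methylmagnesium bromide (MeMgBr), C[Mg]Br
Why: Grignard addition to the aldehyde after deprotonation of the phenol gives the carbinol, whose new centre is uncontrolled and is erased in the next step.

Step 12
Reactants: 19 2-(1-hydroxyethyl)-3,5-bis(methoxymethoxy)-4-Lav-phenol
Product: 20 1-[6-hydroxy-2,4-bis(methoxymethoxy)-3-Lav-phenyl]ethan-1-one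
Conditions: activated MnO2 (15 equiv), CH2Cl2, rt
Reagents that add atoms: none
Why: Chemoselective benzylic oxidation by MnO2 gives the hydrogen-bonded 2-hydroxyacetophenone without touching alkenes, MOM ethers or the phenol.

Step 13
Reactants: 21 4-hydroxy-2-methoxybenzaldehyde
Product: 22 2-methoxy-4-(methoxymethoxy)benzaldehyde
Conditions: MOMCl (1.3 equiv), i-Pr2NEt (2 equiv), CH2Cl2, 0 °C → rt
Reagents that add atoms: chloromethyl methyl ether (MOMCl), COCCl
Why: O-alkylation of the phenol protects it as the base-stable MOM ether and leaves the aldehyde free.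

Step 14
Reactants: 20 1-[6-hydroxy-2,4-bis(methoxymethoxy)-3-Lav-phenyl]ethan-1-one; 22 2-methoxy-4-(methoxymethoxy)benzaldehyde
Product: 24 (2E)-1-[6-hydroxy-2,4-bis(methoxymethoxy)-3-Lav-phenyl]-3-[2-methoxy-4-(methoxymethoxy)phenyl]prop-2-en-1-one, via aldol adduct 23 (not isolated)
Conditions: 22 (1.2 equiv), KOH (10 equiv), EtOH–H2O, rt, 36–48 h; then AcOH to pH 5 at 0 °C
Reagents that add atoms: none
Why: Claisen–Schmidt crossed aldol condensation, in which the potassium enolate of the methyl ketone adds to the non-enolisable aldehyde and the adduct dehydrates (E1cB) to the (E)-enone, forming the future C2–C3 bond and uniting the two halves under conditions that MOM ethers and the non-acidic side-chain stereocentre tolerate.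

Step 15
Reactants: 24 (2E)-1-[6-hydroxy-2,4-bis(methoxymethoxy)-3-Lav-phenyl]-3-[2-methoxy-4-(methoxymethoxy)phenyl]prop-2-en-1-one
Product: 25 (2RS)-2-[2-methoxy-4-(methoxymethoxy)phenyl]-5,7-bis(methoxymethoxy)-6-Lav-2,3-dihydro-4H-chromen-4-one (C2 epimers, about 1:1)
Conditions: NaOAc (10 equiv), EtOH, reflux, 24–36 h; recovered 24 resubmitted
Reagents that add atoms: none
Why: Base-mediated intramolecular oxa-Michael addition of the only free phenol closes ring C, and because the other ortho oxygen is a MOM ether only the 6-substituted flavanone can form, with C2 created without control.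

Step 16
Reactants: 25 (2RS)-2-[2-methoxy-4-(methoxymethoxy)phenyl]-5,7-bis(methoxymethoxy)-6-Lav-2,3-dihydro-4H-chromen-4-one
Product: 26 (2S)-2-[2-methoxy-4-(methoxymethoxy)phenyl]-5,7-bis(methoxymethoxy)-6-Lav-2,3-dihydro-4H-chromen-4-one
Conditions: RhCl(Cp*)[(R,R)-TsDPEN] (1 mol %), HCO2H/Et3N (5:2), EtOAc, rt, to about 55% conversion (HPLC control); chromatography
Reagents that add atoms: none
Why: Noyori–Ikariya asymmetric transfer hydrogenation run as a kinetic resolution, in which the (R,R)-catalyst delivers hydride to give a (4R)-carbinol and only the (2R)-epimer can do so through the favoured cis pathway, so the (2S)-ketone is recovered with C2 fixed and the isolated alkenes untouched.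

Step 17
Reactants: 26 (2S)-2-[2-methoxy-4-(methoxymethoxy)phenyl]-5,7-bis(methoxymethoxy)-6-Lav-2,3-dihydro-4H-chromen-4-one
Product: 27 (2S)-5,7-dihydroxy-2-(4-hydroxy-2-methoxyphenyl)-6-Lav-2,3-dihydro-4H-chromen-4-one
Conditions: 3 M aqueous HCl/MeOH (1:4), 45 °C, 2–3 h, stopped as soon as 26 and partly protected species are gone
Reagents that add atoms: none
Why: Acid-catalysed acetal methanolysis removes the three MOM groups under conditions of the kind used to free prenylated flavanones, and neither C2 (not enolisable, ring opening needs base) nor the side-chain stereocentre is involved.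

## Compound list

1 | (4R)-4-benzyl-1,3-oxazolidin-2-one | O=C1N[C@H](Cc2ccccc2)CO1 | starting material
2 | 3-methylbut-2-enoyl chloride | CC(C)=CC(=O)Cl | starting material
3 | lithium (4R)-4-benzyl-2-oxo-1,3-oxazolidin-3-ide | [Li+].O=C1[N-][C@H](Cc2ccccc2)CO1 | intermediate
4 | (4R)-4-benzyl-3-(3-methylbut-2-enoyl)-1,3-oxazolidin-2-one | CC(C)=CC(=O)N1[C@H](Cc2ccccc2)COC1=O | intermediate
5 | 1-bromo-3-methylbut-2-ene | CC(C)=CCBr | starting material
6 | sodium (1Z)-1-[(4R)-4-benzyl-2-oxo-1,3-oxazolidin-3-yl]-3-methylbuta-1,3-dien-1-olate | [Na+].C=C(C)/C=C(\[O-])N1[C@H](Cc2ccccc2)COC1=O | intermediate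
7 | (4R)-4-benzyl-3-[(2R)-5-methyl-2-(prop-1-en-2-yl)hex-4-enoyl]-1,3-oxazolidin-2-one | C=C(C)[C@@H](CC=C(C)C)C(=O)N1[C@H](Cc2ccccc2)COC1=O | intermediate
8 | (2R)-5-methyl-2-(prop-1-en-2-yl)hex-4-en-1-ol, (R)-lavandulol | C=C(C)[C@@H](CC=C(C)C)CO | intermediate
9 | (3R)-3-(iodomethyl)-2,6-dimethylhepta-1,5-diene, (R)-lavandulyl iodide | C=C(C)[C@@H](CC=C(C)C)CI | intermediate
10 | benzene-1,3,5-triol (phloroglucinol) | Oc1cc(O)cc(O)c1 | starting material
11 | 3,5-bis(methoxymethoxy)phenol | COCOc1cc(O)cc(OCOC)c1 | intermediate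
12 | [3,5-bis(methoxymethoxy)phenoxy]tri(propan-2-yl)silane | COCOc1cc(O[Si](C(C)C)(C(C)C)C(C)C)cc(OCOC)c1 | intermediate
13 | {2,6-bis(methoxymethoxy)-4-[tri(propan-2-yl)silyloxy]phenyl}lithium | [Li]c1c(OCOC)cc(O[Si](C(C)C)(C(C)C)C(C)C)cc1OCOC | intermediate
14 | [4-iodo-3,5-bis(methoxymethoxy)phenoxy]tri(propan-2-yl)silane | Ic1c(OCOC)cc(O[Si](C(C)C)(C(C)C)C(C)C)cc1OCOC | intermediate
15 | iodo[(2R)-5-methyl-2-(prop-1-en-2-yl)hex-4-en-1-yl]zinc | C=C(C)[C@@H](CC=C(C)C)C[Zn]I | intermediate
16 | {3,5-bis(methoxymethoxy)-4-[(2S)-5-methyl-2-(prop-1-en-2-yl)hex-4-en-1-yl]phenoxy}tri(propan-2-yl)silane | C=C(C)[C@@H](CC=C(C)C)Cc1c(OCOC)cc(O[Si](C(C)C)(C(C)C)C(C)C)cc1OCOC | intermediate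
17 | 3,5-bis(methoxymethoxy)-4-[(2S)-5-methyl-2-(prop-1-en-2-yl)hex-4-en-1-yl]phenol | C=C(C)[C@@H](CC=C(C)C)Cc1c(OCOC)cc(O)cc1OCOC | intermediate
18 | 6-hydroxy-2,4-bis(methoxymethoxy)-3-[(2S)-5-methyl-2-(prop-1-en-2-yl)hex-4-en-1-yl]benzaldehyde | C=C(C)[C@@H](CC=C(C)C)Cc1c(OCOC)cc(O)c(C=O)c1OCOC | intermediate
19 | 2-(1-hydroxyethyl)-3,5-bis(methoxymethoxy)-4-[(2S)-5-methyl-2-(prop-1-en-2-yl)hex-4-en-1-yl]phenol (carbinol epimers) | C=C(C)[C@@H](CC=C(C)C)Cc1c(OCOC)cc(O)c(C(C)O)c1OCOC | intermediate
20 | 1-{6-hydroxy-2,4-bis(methoxymethoxy)-3-[(2S)-5-methyl-2-(prop-1-en-2-yl)hex-4-en-1-yl]phenyl}ethan-1-one | C=C(C)[C@@H](CC=C(C)C)Cc1c(OCOC)cc(O)c(C(C)=O)c1OCOC | intermediate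
21 | 4-hydroxy-2-methoxybenzaldehyde | COc1cc(O)ccc1C=O | starting material
22 | 2-methoxy-4-(methoxymethoxy)benzaldehyde | COCOc1ccc(C=O)c(OC)c1 | intermediate
23 | 3-hydroxy-1-{6-hydroxy-2,4-bis(methoxymethoxy)-3-[(2S)-5-methyl-2-(prop-1-en-2-yl)hex-4-en-1-yl]phenyl}-3-[2-methoxy-4-(methoxymethoxy)phenyl]propan-1-one (carbinol epimers) | C=C(C)[C@@H](CC=C(C)C)Cc1c(OCOC)cc(O)c(C(=O)CC(O)c2ccc(OCOC)cc2OC)c1OCOC | intermediate
24 | (2E)-1-{6-hydroxy-2,4-bis(methoxymethoxy)-3-[(2S)-5-methyl-2-(prop-1-en-2-yl)hex-4-en-1-yl]phenyl}-3-[2-methoxy-4-(methoxymethoxy)phenyl]prop-2-en-1-one | C=C(C)[C@@H](CC=C(C)C)Cc1c(OCOC)cc(O)c(C(=O)/C=C/c2ccc(OCOC)cc2OC)c1OCOC | intermediate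
25 | (2RS)-2-[2-methoxy-4-(methoxymethoxy)phenyl]-5,7-bis(methoxymethoxy)-6-[(2S)-5-methyl-2-(prop-1-en-2-yl)hex-4-en-1-yl]-2,3-dihydro-4H-chromen-4-one | C=C(C)[C@@H](CC=C(C)C)Cc1c(OCOC)cc2c(c1OCOC)C(=O)CC(c1ccc(OCOC)cc1OC)O2 | intermediate
26 | (2S)-2-[2-methoxy-4-(methoxymethoxy)phenyl]-5,7-bis(methoxymethoxy)-6-[(2S)-5-methyl-2-(prop-1-en-2-yl)hex-4-en-1-yl]-2,3-dihydro-4H-chromen-4-one | C=C(C)[C@@H](CC=C(C)C)Cc1c(OCOC)cc2c(c1OCOC)C(=O)C[C@@H](c1ccc(OCOC)cc1OC)O2 | intermediate
27 | (2S)-5,7-dihydroxy-2-(4-hydroxy-2-methoxyphenyl)-6-[(2S)-5-methyl-2-(prop-1-en-2-yl)hex-4-en-1-yl]-2,3-dihydro-4H-chromen-4-one | C=C(C)[C@@H](CC=C(C)C)Cc1c(O)cc2c(c1O)C(=O)C[C@@H](c1ccc(O)cc1OC)O2 | target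

## Step count and weak points

Total step count: 17.
Longest linear sequence: 13 steps (1, 2, 3, 4, 8, 9, 10, 11, 12, 14, 15, 16, 17).

**Step 8 (Negishi coupling).** The aryl iodide is electron-rich and flanked by two OMOM groups, and the alkylzinc is β-branched, so slow coupling, β-hydride elimination or protodezincation may lower the yield. The fallback is a catalyst-free SN2 union that sets out from 8 and 12 and comes back at 16. Alcohol 8 is treated with Tf2O and 2,6-lutidine in CH2Cl2 at −78 °C to give (2R)-5-methyl-2-(prop-1-en-2-yl)hex-4-en-1-yl trifluoromethanesulfonate F1, which is used cold and at once. Silyl ether 12 is lithiated as in step 7 to aryllithium 13, which displaces the primary triflate in THF at −78 → −20 °C and gives 16 directly, so that iodide 14 and zinc reagent 15 are bypassed.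

**Step 16 (kinetic resolution).** The ketone is hindered by the 5-OMOM group and the selectivity factor on this substrate is not known, so the recovered ketone may not reach high purity at an acceptable recovery. The fallback harvests the wanted epimer as an alcohol instead of as unreacted ketone; it sets out from 25 and comes back at 26. Mixture 25 is reduced with the enantiomeric catalyst RhCl(Cp*)[(S,S)-TsDPEN] and HCO2H/Et3N to about 40% conversion, so that the (2S)-epimer is the one converted, into (2S,4S)-2-[2-methoxy-4-(methoxymethoxy)phenyl]-5,7-bis(methoxymethoxy)-6-Lav-3,4-dihydro-2H-chromen-4-ol F2. Any trans-alcohol from the mismatched epimer is an ordinary diastereomer and is removed on silica. F2 is then re-oxidised with Dess–Martin periodinane and NaHCO3 in CH2Cl2 to 26.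

**Step 17 (global MOM removal).** Brønsted acid may add the 5-OH or 7-OH across the isopropenyl group (chroman formation), isomerise the side-chain alkene or erode C2 in the electron-rich benzylic ether. The fallback replaces protic solvolysis by a silyl exchange; it sets out from 26 and comes back at 27. Me3SiOTf and 2,2'-bipyridyl in CH2Cl2 at 0 °C → rt exchange each aryl MOM ether for a silyl ether without free acid, giving (2S)-2-[2-methoxy-4-(trimethylsilyloxy)phenyl]-6-Lav-5,7-bis(trimethylsilyloxy)-2,3-dihydro-4H-chromen-4-one F3. Its Si–O bonds are then hydrolysed with water in THF at rt to give 27.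

## Further compounds

F1 | step 8 | (2R)-5-methyl-2-(prop-1-en-2-yl)hex-4-en-1-yl trifluoromethanesulfonate | C=C(C)[C@@H](CC=C(C)C)COS(=O)(=O)C(F)(F)F
F2 | step 16 | (2S,4S)-2-[2-methoxy-4-(methoxymethoxy)phenyl]-5,7-bis(methoxymethoxy)-6-[(2S)-5-methyl-2-(prop-1-en-2-yl)hex-4-en-1-yl]-3,4-dihydro-2H-chromen-4-ol | C=C(C)[C@@H](CC=C(C)C)Cc1c(OCOC)cc2c(c1OCOC)[C@@H](O)C[C@@H](c1ccc(OCOC)cc1OC)O2
F3 | step 17 | (2S)-2-[2-methoxy-4-(trimethylsilyloxy)phenyl]-6-[(2S)-5-methyl-2-(prop-1-en-2-yl)hex-4-en-1-yl]-5,7-bis(trimethylsilyloxy)-2,3-dihydro-4H-chromen-4-one | C=C(C)[C@@H](CC=C(C)C)Cc1c(O[Si](C)(C)C)cc2c(c1O[Si](C)(C)C)C(=O)C[C@@H](c1ccc(O[Si](C)(C)C)cc1OC)O2
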